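**Retrosynthetic overview**
- The strategy rests on the trans-fused decalin (rings A and B): C5–H lies between two quaternary carbons, C4 (axial CH3, equatorial carbon chain) and C10 (CH3), and the C8=C9 alkene marks where a cation–alkene cascade would stop. This is the footprint of an (E)-alkene cyclised in a chair–chair fold.
- Key disconnection: C4–C5 and C9–C10, made together when a Lewis acid opens a (2S,3S)-epoxide at C4 and a β-keto ester enol ends the cascade; ring A closes first and ring B follows in the same operation.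
- The epoxide comes from geranyl acetate (allylic oxidation, Sharpless epoxidation, silylation); the keto ester comes from methyl acetoacetate dianion.
- After cyclisation: C3 deoxygenation; C8 methyl by enol triflate/cuprate; C18 to homoprenyl (Wittig, hydroboration–Suzuki); C9 ester to allylic bromide, second acetoacetate unit, (E)-enoate by enol phosphate/cuprate; hydrolysis.

Key step: step 7

Remark on numbering: decalin positions follow labdane usage (C1–C4 and C10, C5 in ring A; C5–C10 in ring B; C18 = equatorial carbon on C4, C11 = carbon on C9); α is the face of H-5, β the face of the C10 methyl.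
Remark on the chemistry: keto ester 11 is drawn as the keto tautomer with the ester equatorial (9β); C9 is epimerisable and becomes sp2 in step 10. The homoprenyl chain is built before the C9 side chain so that the base-sensitive (E)-enoate never meets the Wittig ylide. The two acetoacetate couplings use different dianion salts: the sodium lithium salt (NaH, then n-BuLi) for the robust primary allylic bromide 7, and the dilithium salt (two equivalents of LiN(i-Pr)2) for the ionisation-prone bromide 23, so that no alkyllithium ever meets 23.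

Step 1
Reactants: 1 geranyl acetate
Product: 2 (2E,6E)-8-hydroxygeranyl acetate
Conditions: SeO2 (cat.), t-BuOOH, salicylic acid (cat.), CH2Cl2, rt
Reagents that add atoms: selenium dioxide, O=[Se]=O (transfers the oxygen); tert-butyl hydroperoxide, CC(C)(C)OO (terminal oxidant)
Why: SeO2 allylic oxidation (ene reaction, then [2,3]-sigmatropic shift) should hydroxylate the (E)-methyl of the electron-rich terminal alkene, the acetoxy-bearing C2=C3 alkene being deactivated.

Step 2
Reactants: 2 (2E,6E)-8-hydroxygeranyl acetate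
Product: 3 (6S,7S)-6,7-epoxy-8-hydroxygeranyl acetate
Conditions: Ti(OiPr)4 (cat.), L-(+)-diethyl tartrate (cat.), t-BuOOH, 4 Å MS, CH2Cl2, −20 °C
Reagents that add atoms: tert-butyl hydroperoxide, CC(C)(C)OO
Why: Sharpless asymmetric epoxidation acts only on the allylic alcohol alkene, and the titanium L-(+)-tartrate complex should deliver oxygen to the face that gives the (2S,3S)-epoxy alcohol, as for other (E)-2-methylalk-2-en-1-ols, which sets both epoxide stereocentres.

Step 3
Reactants: 3 (6S,7S)-6,7-epoxy-8-hydroxygeranyl acetate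
Product: 4 (6S,7S)-8-(tert-butyldiphenylsilyloxy)-6,7-epoxygeranyl acetate
Conditions: TBDPSCl, imidazole, CH2Cl2, 0 °C to rt
Reagents that add atoms: tert-butyldiphenylsilyl chloride, CC(C)(C)[Si](Cl)(c1ccccc1)c1ccccc1
Why: Silylation of the primary alcohol gives a bulky, poorly chelating ether that blocks Payne rearrangement and should survive SnCl4.

Step 4
Reactants: 4 (6S,7S)-8-(tert-butyldiphenylsilyloxy)-6,7-epoxygeranyl acetate
Product: 5 (6S,7S)-8-(tert-butyldiphenylsilyloxy)-6,7-epoxygeraniol
Conditions: K2CO3 (cat.), MeOH, 0 °C to rt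
Reagents that add atoms: none
Why: Base-catalysed transesterification removes the acetate while the trisubstituted epoxide and the silyl ether are inert to methoxide at this temperature.

Step 5
Reactants: 5 (6S,7S)-8-(tert-butyldiphenylsilyloxy)-6,7-epoxygeraniol
Product: 7 (6S,7S)-8-(tert-butyldiphenylsilyloxy)-6,7-epoxygeranyl bromide, via allylic mesylate 6 (not isolated)
Conditions: MsCl, Et3N, THF, −40 °C; then LiBr, THF, 0 °C
Reagents that add atoms: lithium bromide, [Li+].[Br-]; methanesulfonyl chloride, CS(=O)(=O)Cl (its atoms stay only in 6)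
Why: Mesylation followed by SN2 displacement with bromide under cold, non-acidic conditions should keep the epoxide closed and the (E)-alkene geometry intact.

Step 6
Reactants: 7 (6S,7S)-8-(tert-butyldiphenylsilyloxy)-6,7-epoxygeranyl bromide; 8 methyl acetoacetate
Product: 10 methyl (6E,10S,11S)-12-(tert-butyldiphenylsilyloxy)-10,11-epoxy-7,11-dimethyl-3-oxododec-6-enoate, via acetoacetate dianion 9 (not isolated)
Conditions: 8, NaH, THF, 0 °C; n-BuLi, 0 °C; then 7, 0 °C; aq. quench
Reagents that add atoms: methyl acetoacetate 8, COC(=O)CC(C)=O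
Why: γ-Alkylation of the acetoacetate dianion occurs at its more basic terminal carbon by SN2 at the primary allylic bromide, faster than any attack on the hindered epoxide.

Step 7
Reactants: 10 methyl (6E,10S,11S)-12-(tert-butyldiphenylsilyloxy)-10,11-epoxy-7,11-dimethyl-3-oxododec-6-enoate
Product: 11 methyl 4α-[(tert-butyldiphenylsilyloxy)methyl]-3β-hydroxy-4β,10β-dimethyl-8-oxo-5α-decalin-9β-carboxylate
Conditions: SnCl4 (2.5 equiv), CH2Cl2, −78 to −20 °C; aq. NaHCO3
Reagents that add atoms: none
Why: SnCl4 binds the epoxide oxygen (a second equivalent is held by the keto ester as its tin-bound enol), the C4–O bond stretches at the fully substituted carbon, the C5=C10 alkene attacks C4 from the side opposite the leaving oxygen and the enol carbon C9 captures the developing tertiary cation at C10, so that C4–C5 and C9–C10 form in one chair–chair array. The closest known reactions are the Lewis-acid epoxy-polyene cyclisation of 2,3-epoxy alcohol derivatives and the SnCl4 cyclisation of polyene β-keto esters. Ring A closes 6-endo-trig at the alkene with the epoxide C–O bond breaking outside the new ring, and ring B closes as a six-membered C-alkylation of the endocyclic enol (6-enolendo). C4 is inverted by backside attack, which places the CH2OSi group (trans to the chain on the epoxide) equatorial and the methyl axial; C5 and C10 follow from antiperiplanar addition across the (E)-alkene (trans ring fusion), their sense relative to C3 and C4 follows from the ring A chair with the C3–O bond equatorial, so the (2S,3S)-epoxide fixes the absolute configuration, and C9 settles as the equatorial ester by enolisation before it is erased in step 10. The step needs ionisation at C4 and not C3 (secured by the tertiary centre, although the CH2OSi group slows it, and by a silyl ether too bulky to chelate tin), C- over O-alkylation (the enol ether from O-attack should reopen under SnCl4) and no other nucleophilic alkene, which is why the homoprenyl terminus is added later.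

Step 8
Reactants: 11 methyl 4α-[(tert-butyldiphenylsilyloxy)methyl]-3β-hydroxy-4β,10β-dimethyl-8-oxo-5α-decalin-9β-carboxylate
Product: 12 3β-O-(imidazol-1-ylthiocarbonyl) derivative of 11
Conditions: 1,1'-thiocarbonyldiimidazole, DMAP (cat.), ClCH2CH2Cl, 80 °C
Reagents that add atoms: 1,1'-thiocarbonyldiimidazole, S=C(n1ccnc1)n1ccnc1
Why: Thioacylation of the secondary alcohol under base-free conditions should leave the enolisable β-keto ester (mainly keto form) untouched.

Step 9
Reactants: 12 3β-O-(imidazol-1-ylthiocarbonyl) derivative of 11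
Product: 13 methyl 4α-[(tert-butyldiphenylsilyloxy)methyl]-4β,10β-dimethyl-8-oxo-5α-decalin-9β-carboxylate
Conditions: Bu3SnH, AIBN (cat.), toluene, 100 °C
Reagents that add atoms: none
Why: Barton–McCombie deoxygenation proceeds through a secondary C3 radical that has no β-leaving group and is reduced by the tin hydride; no stereocentre is touched.

Step 10
Reactants: 13 methyl 4α-[(tert-butyldiphenylsilyloxy)methyl]-4β,10β-dimethyl-8-oxo-5α-decalin-9β-carboxylate
Product: 14 methyl 4α-[(tert-butyldiphenylsilyloxy)methyl]-4β,10β-dimethyl-8-(trifluoromethylsulfonyloxy)-5α-decal-8-ene-9-carboxylate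
Conditions: NaH, THF, 0 °C; then PhNTf2, 0 °C to rt
Reagents that add atoms: N-phenylbis(trifluoromethanesulfonimide), O=S(=O)(N(c1ccccc1)S(=O)(=O)C(F)(F)F)C(F)(F)F
Why: O-Triflation of the sodium enolate of the β-keto ester fixes the C8=C9 double bond in conjugation with the ester.

Step 11
Reactants: 14 methyl 4α-[(tert-butyldiphenylsilyloxy)methyl]-4β,10β-dimethyl-8-(trifluoromethylsulfonyloxy)-5α-decal-8-ene-9-carboxylate
Product: 15 methyl 4α-[(tert-butyldiphenylsilyloxy)methyl]-4β,8,10β-trimethyl-5α-decal-8-ene-9-carboxylate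
Conditions: Me2CuLi (from CuI, 2 MeLi), Et2O, −20 to 0 °C
Reagents that add atoms: lithium dimethylcuprate, [Li+].C[Cu-]C
Why: Conjugate addition–elimination of the cuprate on the β-triflyloxy enoate replaces the triflate by methyl at C8 and leaves the tetrasubstituted C8=C9 enoate.

Step 12
Reactants: 15 methyl 4α-[(tert-butyldiphenylsilyloxy)methyl]-4β,8,10β-trimethyl-5α-decal-8-ene-9-carboxylate
Product: 16 methyl 4α-(hydroxymethyl)-4β,8,10β-trimethyl-5α-decal-8-ene-9-carboxylate
Conditions: Bu4NF, THF, 50 °C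
Reagents that add atoms: none
Why: Fluoride-induced desilylation frees the neopentylic C18 alcohol, and the hindered tetrasubstituted enoate should resist the basic medium.

Step 13
Reactants: 16 methyl 4α-(hydroxymethyl)-4β,8,10β-trimethyl-5α-decal-8-ene-9-carboxylate
Product: 17 methyl 4α-formyl-4β,8,10β-trimethyl-5α-decal-8-ene-9-carboxylate
Conditions: Dess–Martin periodinane, NaHCO3, CH2Cl2, rt
Reagents that add atoms: none
Why: Dess–Martin oxidation gives the aldehyde, which has a quaternary α-carbon and so cannot epimerise at C4.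

Step 14
Reactants: 17 methyl 4α-formyl-4β,8,10β-trimethyl-5α-decal-8-ene-9-carboxylate
Product: 18 methyl 4α-ethenyl-4β,8,10β-trimethyl-5α-decal-8-ene-9-carboxylate
Conditions: Ph3PCH3Br, KOtBu, THF, 0 °C to rt
Reagents that add atoms: methyltriphenylphosphonium bromide, C[P+](c1ccccc1)(c1ccccc1)c1ccccc1.[Br-]
Why: Wittig methylenation with the small unstabilised ylide should reach the hindered aldehyde, while the shielded ester is inert.

Step 15
Reactants: 18 methyl 4α-ethenyl-4β,8,10β-trimethyl-5α-decal-8-ene-9-carboxylate; 19 1-bromo-2-methylprop-1-ene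
Product: 21 methyl 4β,8,10β-trimethyl-4α-(4-methylpent-3-en-1-yl)-5α-decal-8-ene-9-carboxylate, via B-alkyl-9-BBN borane 20 (not isolated)
Conditions: 9-BBN, THF, rt to 60 °C; then 19, Pd(dppf)Cl2 (cat.), aq. K3PO4, DMF, 50 °C
Reagents that add atoms: 1-bromo-2-methylprop-1-ene 19, CC(C)=CBr; 9-BBN, B1C2CCCC1CCC2 (boron stays only in 20)
Why: Anti-Markovnikov hydroboration by 9-BBN is selective for the monosubstituted alkene over the tetrasubstituted enoate, and B-alkyl Suzuki–Miyaura coupling (oxidative addition of the vinyl bromide to zerovalent palladium, base-assisted transmetalation, reductive elimination) joins the primary alkyl group to the alkenyl carbon.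

Step 16
Reactants: 21 methyl 4β,8,10β-trimethyl-4α-(4-methylpent-3-en-1-yl)-5α-decal-8-ene-9-carboxylate
Product: 22 [4β,8,10β-trimethyl-4α-(4-methylpent-3-en-1-yl)-5α-decal-8-en-9-yl]methanol
Conditions: i-Bu2AlH, CH2Cl2, −78 to 0 °C; aq. potassium sodium tartrate
Reagents that add atoms: none
Why: 1,2-Reduction of the conjugated ester by the aluminium hydride gives the allylic alcohol without touching either alkene.

Step 17
Reactants: 22 [4β,8,10β-trimethyl-4α-(4-methylpent-3-en-1-yl)-5α-decal-8-en-9-yl]methanol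
Product: 23 9-(bromomethyl)-4β,8,10β-trimethyl-4α-(4-methylpent-3-en-1-yl)-5α-decal-8-ene
Conditions: CBr4, PPh3, CH2Cl2, −20 to 0 °C; used at once
Reagents that add atoms: carbon tetrabromide, BrC(Br)(Br)Br
Why: The Appel reaction converts the primary allylic alcohol into the bromide under neutral conditions that spare the acid-sensitive trisubstituted alkene.

Step 18
Reactants: 23 9-(bromomethyl)-4β,8,10β-trimethyl-4α-(4-methylpent-3-en-1-yl)-5α-decal-8-ene; 8 methyl acetoacetate
Product: 25 methyl 3-oxo-5-[4β,8,10β-trimethyl-4α-(4-methylpent-3-en-1-yl)-5α-decal-8-en-9-yl]pentanoate, via dilithium acetoacetate dianion 24 (not isolated)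
Conditions: 8, LiN(i-Pr)2 (2.1 equiv), THF, −78 to 0 °C; then 23, −78 to 0 °C; aq. NH4Cl
Reagents that add atoms: methyl acetoacetate 8, COC(=O)CC(C)=O
Why: γ-Alkylation of the dilithium acetoacetate dianion (formed with two equivalents of the amide base, so that no alkyllithium can attack the labile halide) by SN2 at the primary allylic carbon C11 forms the C11–C12 bond, attack at the fully substituted C8 (SN2′) being sterically disfavoured.

Step 19
Reactants: 25 methyl 3-oxo-5-[4β,8,10β-trimethyl-4α-(4-methylpent-3-en-1-yl)-5α-decal-8-en-9-yl]pentanoate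
Product: 26 methyl (2Z)-3-(diethoxyphosphoryloxy)-5-[4β,8,10β-trimethyl-4α-(4-methylpent-3-en-1-yl)-5α-decal-8-en-9-yl]pent-2-enoate
Conditions: NaH, Et2O, 0 °C; then ClP(O)(OEt)2, 0 °C
Reagents that add atoms: diethyl chlorophosphate, CCOP(=O)(Cl)OCC
Why: O-Phosphorylation of the sodium enolate, held in a chelate between the enolate oxygen and the ester carbonyl, should give the (Z)-enol phosphate.

Step 20
Reactants: 26 methyl (2Z)-3-(diethoxyphosphoryloxy)-5-[4β,8,10β-trimethyl-4α-(4-methylpent-3-en-1-yl)-5α-decal-8-en-9-yl]pent-2-enoate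
Product: 27 methyl (2E)-3-methyl-5-[4β,8,10β-trimethyl-4α-(4-methylpent-3-en-1-yl)-5α-decal-8-en-9-yl]pent-2-enoate
Conditions: Me2CuLi (from CuI, 2 MeLi), Et2O, −78 to −45 °C
Reagents that add atoms: lithium dimethylcuprate, [Li+].C[Cu-]C
Why: Cuprate addition–elimination on the β-phosphoryloxy enoate at low temperature replaces phosphate by methyl with retention, so the (Z)-enol phosphate should give the (E)-enoate.

Step 21
Reactants: 27 methyl (2E)-3-methyl-5-[4β,8,10β-trimethyl-4α-(4-methylpent-3-en-1-yl)-5α-decal-8-en-9-yl]pent-2-enoate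
Product: 28 (2E)-3-methyl-5-[(4aS,5S,8aS)-2,5,8a-trimethyl-5-(4-methylpent-3-en-1-yl)-3,4,4a,5,6,7,8,8a-octahydronaphthalen-1-yl]pent-2-enoic acid
Conditions: LiOH, THF/MeOH/H2O, 50 °C; then 1 M HCl
Reagents that add atoms: lithium hydroxide, [Li+].[OH-]
Why: Saponification of the unhindered methyl ester under mild conditions should not move or isomerise the alkenes.

**Compound list**
1 | geranyl acetate, (2E)-3,7-dimethylocta-2,6-dien-1-yl acetate | CC(C)=CCC/C(C)=C/COC(C)=O | starting material
2 | (2E,6E)-8-hydroxy-3,7-dimethylocta-2,6-dien-1-yl acetate | OC/C(C)=C/CC/C(C)=C/COC(C)=O | intermediate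
3 | (2E)-5-[(2S,3S)-3-(hydroxymethyl)-3-methyloxiran-2-yl]-3-methylpent-2-en-1-yl acetate | OC[C@]1(C)O[C@H]1CC/C(C)=C/COC(C)=O | intermediate
4 | (2E)-5-[(2S,3S)-3-[(tert-butyldiphenylsilyloxy)methyl]-3-methyloxiran-2-yl]-3-methylpent-2-en-1-yl acetate | CC(C)(C)[Si](c1ccccc1)(c1ccccc1)OC[C@]1(C)O[C@H]1CC/C(C)=C/COC(C)=O | intermediate
5 | (2E)-5-[(2S,3S)-3-[(tert-butyldiphenylsilyloxy)methyl]-3-methyloxiran-2-yl]-3-methylpent-2-en-1-ol | CC(C)(C)[Si](c1ccccc1)(c1ccccc1)OC[C@]1(C)O[C@H]1CC/C(C)=C/CO | intermediate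
6 | methanesulfonate of 5 | CC(C)(C)[Si](c1ccccc1)(c1ccccc1)OC[C@]1(C)O[C@H]1CC/C(C)=C/COS(C)(=O)=O | intermediate (not isolated)
7 | tert-butyl{[(2S,3S)-3-[(3E)-5-bromo-3-methylpent-3-en-1-yl]-2-methyloxiran-2-yl]methoxy}diphenylsilane | CC(C)(C)[Si](c1ccccc1)(c1ccccc1)OC[C@]1(C)O[C@H]1CC/C(C)=C/CBr | intermediate
8 | methyl acetoacetate | COC(=O)CC(C)=O | starting material
9 | methyl acetoacetate dianion (sodium lithium salt) | COC(=O)[CH-]C(=O)[CH2-].[Na+].[Li+] | intermediate (not isolated)
10 | methyl (6E,10S,11S)-12-(tert-butyldiphenylsilyloxy)-10,11-epoxy-7,11-dimethyl-3-oxododec-6-enoate | CC(C)(C)[Si](c1ccccc1)(c1ccccc1)OC[C@]1(C)O[C@H]1CC/C(C)=C/CCC(=O)CC(=O)OC | intermediate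
11 | methyl 4α-[(tert-butyldiphenylsilyloxy)methyl]-3β-hydroxy-4β,10β-dimethyl-8-oxo-5α-decalin-9β-carboxylate | CC(C)(C)[Si](c1ccccc1)(c1ccccc1)OC[C@]1(C)[C@@H](O)CC[C@]2(C)[C@@H](C(=O)OC)C(=O)CC[C@@H]12 | intermediate
12 | 3β-O-(imidazol-1-ylthiocarbonyl) derivative of 11 | CC(C)(C)[Si](c1ccccc1)(c1ccccc1)OC[C@]1(C)[C@@H](OC(=S)n3ccnc3)CC[C@]2(C)[C@@H](C(=O)OC)C(=O)CC[C@@H]12 | intermediate
13 | methyl 4α-[(tert-butyldiphenylsilyloxy)methyl]-4β,10β-dimethyl-8-oxo-5α-decalin-9β-carboxylate | CC(C)(C)[Si](c1ccccc1)(c1ccccc1)OC[C@]1(C)CCC[C@]2(C)[C@@H](C(=O)OC)C(=O)CC[C@@H]12 | intermediate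
14 | methyl 4α-[(tert-butyldiphenylsilyloxy)methyl]-4β,10β-dimethyl-8-(trifluoromethylsulfonyloxy)-5α-decal-8-ene-9-carboxylate | CC(C)(C)[Si](c1ccccc1)(c1ccccc1)OC[C@]1(C)CCC[C@]2(C)C(C(=O)OC)=C(OS(=O)(=O)C(F)(F)F)CC[C@@H]12 | intermediate
15 | methyl 4α-[(tert-butyldiphenylsilyloxy)methyl]-4β,8,10β-trimethyl-5α-decal-8-ene-9-carboxylate | CC(C)(C)[Si](c1ccccc1)(c1ccccc1)OC[C@]1(C)CCC[C@]2(C)C(C(=O)OC)=C(C)CC[C@@H]12 | intermediate
16 | methyl 4α-(hydroxymethyl)-4β,8,10β-trimethyl-5α-decal-8-ene-9-carboxylate | OC[C@]1(C)CCC[C@]2(C)C(C(=O)OC)=C(C)CC[C@@H]12 | intermediate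
17 | methyl 4α-formyl-4β,8,10β-trimethyl-5α-decal-8-ene-9-carboxylate | O=C[C@]1(C)CCC[C@]2(C)C(C(=O)OC)=C(C)CC[C@@H]12 | intermediate
18 | methyl 4α-ethenyl-4β,8,10β-trimethyl-5α-decal-8-ene-9-carboxylate | C=C[C@]1(C)CCC[C@]2(C)C(C(=O)OC)=C(C)CC[C@@H]12 | intermediate
19 | 1-bromo-2-methylprop-1-ene | CC(C)=CBr | starting material
20 | methyl 4α-[2-(9-borabicyclo[3.3.1]nonan-9-yl)ethyl]-4β,8,10β-trimethyl-5α-decal-8-ene-9-carboxylate | C1CCC2CCCC1B2CC[C@]1(C)CCC[C@]2(C)C(C(=O)OC)=C(C)CC[C@@H]12 | intermediate (not isolated)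
21 | methyl 4β,8,10β-trimethyl-4α-(4-methylpent-3-en-1-yl)-5α-decal-8-ene-9-carboxylate | CC(C)=CCC[C@]1(C)CCC[C@]2(C)C(C(=O)OC)=C(C)CC[C@@H]12 | intermediate
22 | [4β,8,10β-trimethyl-4α-(4-methylpent-3-en-1-yl)-5α-decal-8-en-9-yl]methanol | CC(C)=CCC[C@]1(C)CCC[C@]2(C)C(CO)=C(C)CC[C@@H]12 | intermediate
23 | 9-(bromomethyl)-4β,8,10β-trimethyl-4α-(4-methylpent-3-en-1-yl)-5α-decal-8-ene | CC(C)=CCC[C@]1(C)CCC[C@]2(C)C(CBr)=C(C)CC[C@@H]12 | intermediate
24 | methyl acetoacetate dianion (dilithium salt) | COC(=O)[CH-]C(=O)[CH2-].[Li+].[Li+] | intermediate (not isolated)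
25 | methyl 3-oxo-5-[4β,8,10β-trimethyl-4α-(4-methylpent-3-en-1-yl)-5α-decal-8-en-9-yl]pentanoate | CC(C)=CCC[C@]1(C)CCC[C@]2(C)C(CCC(=O)CC(=O)OC)=C(C)CC[C@@H]12 | intermediate
26 | methyl (2Z)-3-(diethoxyphosphoryloxy)-5-[4β,8,10β-trimethyl-4α-(4-methylpent-3-en-1-yl)-5α-decal-8-en-9-yl]pent-2-enoate | CC(C)=CCC[C@]1(C)CCC[C@]2(C)C(CC/C(OP(=O)(OCC)OCC)=C/C(=O)OC)=C(C)CC[C@@H]12 | intermediate
27 | methyl (2E)-3-methyl-5-[4β,8,10β-trimethyl-4α-(4-methylpent-3-en-1-yl)-5α-decal-8-en-9-yl]pent-2-enoate | CC(C)=CCC[C@]1(C)CCC[C@]2(C)C(CC/C(C)=C/C(=O)OC)=C(C)CC[C@@H]12 | intermediate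
28 | (2E)-3-methyl-5-[(4aS,5S,8aS)-2,5,8a-trimethyl-5-(4-methylpent-3-en-1-yl)-3,4,4a,5,6,7,8,8a-octahydronaphthalen-1-yl]pent-2-enoic acid | CC(C)=CCC[C@]1(C)CCC[C@]2(C)C(CC/C(C)=C/C(=O)O)=C(C)CC[C@@H]12 | target

Total step count: 21
Longest linear sequence: 21 steps (1 to 28)

**Steps most likely to fail**

Step 7. The silyloxymethyl group withdraws electron density from C4, so ionisation may be slow. Rearrangement of the opened epoxide to a carbonyl compound (hydride or alkyl shift from C3), chloride capture at C4, arrest after ring A and O-alkylation by the tin-bound keto ester may then overtake the bicyclisation. The fallback changes the terminating nucleophile to an O-silyl enol ether, which can react only at carbon and leaves the Lewis acid free for the epoxide. It sets out from 10: Me3SiCl/Et3N would give the trimethylsilyl enol ether F1 (enol geometry immaterial), and MeAlCl2 in CH2Cl2 at −78 °C would promote the same chair–chair closure with Mukaiyama-type termination at C9. Loss of the silyl group on aqueous work-up brings the sequence back to 11.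

Step 18. The dianion is strongly basic and bromide 23 is a hindered, readily ionised allylic halide, so elimination to a diene, allylic transposition and decomposition of the halide before C–C bond formation may erode the coupling. The fallback is an acetoacetic ester synthesis followed by olefination, setting out from 23. The soft sodium enolate of 8 (NaH, THF/DMF) would be alkylated at its central carbon to give the 2-acetyl ester F2. Krapcho dealkoxycarbonylation (LiCl, wet DMSO, heat) would give methyl ketone F3. Horner–Wadsworth–Emmons reaction with trimethyl phosphonoacetate (NaH, THF) would give 27, from which the minor (2Z)-ester F4 would be removed by chromatography. The route is rejoined at 27.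

Step 8. Thioacylation of the equatorial C3 hydroxyl, which is neopentylic and flanked by the silyloxymethyl group, may stall, and the reagent may instead attack the enol of the keto ester. The fallback changes the order of events so that the alkoxide-based xanthate method becomes usable. It sets out from 11: one equivalent of NaH deprotonates only the keto ester, and PhNTf2 would give the hydroxy enol triflate F5. Excess Me2CuLi would give the hydroxy enoate F6. NaH, CS2 and MeI would give the S-methyl xanthate F7, and Bu3SnH/AIBN would deliver 15, where the route is rejoined.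

Further compounds
F1 | step 7 | trimethylsilyl enol ether of 10, methyl (6E,10S,11S)-12-(tert-butyldiphenylsilyloxy)-10,11-epoxy-7,11-dimethyl-3-(trimethylsilyloxy)dodeca-2,6-dienoate | CC(C)(C)[Si](c1ccccc1)(c1ccccc1)OC[C@]1(C)O[C@H]1CC/C(C)=C/CCC(O[Si](C)(C)C)=CC(=O)OC
F2 | step 18 | methyl 2-acetyl-3-[4β,8,10β-trimethyl-4α-(4-methylpent-3-en-1-yl)-5α-decal-8-en-9-yl]propanoate (both epimers at the new carbon) | CC(C)=CCC[C@]1(C)CCC[C@]2(C)C(CC(C(C)=O)C(=O)OC)=C(C)CC[C@@H]12
F3 | step 18 | 4-[4β,8,10β-trimethyl-4α-(4-methylpent-3-en-1-yl)-5α-decal-8-en-9-yl]butan-2-one | CC(C)=CCC[C@]1(C)CCC[C@]2(C)C(CCC(C)=O)=C(C)CC[C@@H]12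
F4 | step 18 | (2Z)-isomer of 27 | CC(C)=CCC[C@]1(C)CCC[C@]2(C)C(CC/C(C)=C\C(=O)OC)=C(C)CC[C@@H]12
F5 | step 8 | methyl 4α-[(tert-butyldiphenylsilyloxy)methyl]-3β-hydroxy-4β,10β-dimethyl-8-(trifluoromethylsulfonyloxy)-5α-decal-8-ene-9-carboxylate | CC(C)(C)[Si](c1ccccc1)(c1ccccc1)OC[C@]1(C)[C@@H](O)CC[C@]2(C)C(C(=O)OC)=C(OS(=O)(=O)C(F)(F)F)CC[C@@H]12
F6 | step 8 | methyl 4α-[(tert-butyldiphenylsilyloxy)methyl]-3β-hydroxy-4β,8,10β-trimethyl-5α-decal-8-ene-9-carboxylate | CC(C)(C)[Si](c1ccccc1)(c1ccccc1)OC[C@]1(C)[C@@H](O)CC[C@]2(C)C(C(=O)OC)=C(C)CC[C@@H]12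
F7 | step 8 | 3β-O-(methylsulfanylthiocarbonyl) derivative of F6 (S-methyl xanthate) | CC(C)(C)[Si](c1ccccc1)(c1ccccc1)OC[C@]1(C)[C@@H](OC(=S)SC)CC[C@]2(C)C(C(=O)OC)=C(C)CC[C@@H]12
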